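The earlier runs and the new flask are calculated with made-up constants, and the scatter is random.

The closed, stirred, isothermal flask began with the solid substrate undissolved beside both nucleophiles, and the green run is this same flask followed over its first minutes.

| flask | solid substrate | first nucleophile | second nucleophile | remark | time |
|---|---|---|---|---|---|
| green | 0.73 M | 1.46 M | 0.876 M | the very flask that is asked about, followed so far |  |
| flask | 0.73 M | 1.46 M | 0.876 M |  | 30 min |

green run (percent of the solid substrate charged)

| time / min | target / % | other capture product / % |
|---|---|---|
| 0.667 | 8 | 7 |
| 1.33 | 14 | 23 |
| 2.00 | 22 | 27 |
| 3.00 | 25 | 38 |
| 4.00 | 23 | 40 |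

(standard deviation of a reading: 2 percentage points)

- solid substrate is a solid; its amount is given per volume of the solution
- the earlier runs were read with a standard deviation of 2 percentage points
- at the start none of the solid substrate is in solution

- ratio of target to other capture product at 10 s
- ratio of target to other capture product at 2.0 min
- ratio of target to other capture product at 30 min

I took each capture as first order in its nucleophile, so dividing one rate by the other removed time: target made per other capture product went as first over second nucleophile. In the green run the summed target readings over the summed other readings gave ρ = 0.681. Dividing ρ by the charge ratio 1.67 gave s = 0.409, the apparent selectivity factor: target read per other capture product, per unit of charged first over second nucleophile.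

From 3.00 min to 4.00 min the green target went from 25% to 23% and the other product from 38% to 40%, steps the size of the scatter, so I held the late ratio at s·cB/cD = 0.681, with cB and cD the charges of first and second nucleophile. For the early times I had single readings, 1.14 at 0.667 min and 0.815 at 2.00 min.

The forecast gave 1, 0.75 and 0.2, on the suggestion that “the target is a kinetic product slowly converted into the other product, or that some is lost”; its late ratio stood lower than mine.

The flask gave 1.32, 0.771 and 0.672.

    solid substrate ⇌ starting material, rate k1*(cs1 - [starting material]) while solid is left; crystals form when [starting material] > cs1 (solubility = 0.230 M, k = 0.0645 s⁻¹)
    target ⇌ isomer of the product (K = 1.30, k = 0.0443 s⁻¹)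
    second nucleophile + intermediate → other capture product (k = 13.8 M⁻¹ s⁻¹)
    first nucleophile + intermediate → target (k = 12.6 M⁻¹ s⁻¹)
    starting material → intermediate (k = 0.0347 s⁻¹)

From 15.0 min to 30.0 min this flask held target at 26.4% and other capture product at 39.3%, beside 34.3% of isomer of the product. Against its 0.672, s·cB/cD stood at 0.681. For the neighbour flask charged with 2.5 M of first nucleophile, s gave 1.17, and that flask stood at 1.15 at 30 min.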